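**Plan**

1. Retrosynthesis: the tetrahydrofuran is opened at one O–CH2 bond (1,4-diol, then γ-lactone 12). In the lactone, the C3–CH2Ar bond of one veratryl group is cut (enolate benzylation) and the aryl–CH2 bond of the other is cut (aryl nucleophile on a cyclopropane CH2).
2. Enabling feature: the benzylic CH2 on lactone C4 stands 1,3 to C3, the carbon that must take the second benzyl group and that lies next to the ring C=O. An extra CH2–C3 bond and a temporary CO2Me on C3 turn CH2, C4 and C3 into an acceptor-activated cyclopropane fused to the five-membered lactone (3-oxabicyclo[3.1.0]hexan-2-one).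
3. Forward: dimethyl malonate and (R)-epichlorohydrin give the bicyclic cyclopropane lactone, both rings in one step. Strain-releasing opening by the veratryl nucleophile forms the aryl–CH2 bond, and the enolate set free is benzylated in the same flask.
4. The helpers are then taken out: CO2Me by Krapcho dealkoxycarbonylation, the lactone oxidation level by LiAlH4. The tetrahydrofuran ring is closed last by C–O bond formation from the diol.
5. Stereochemistry: one ring stereocentre comes from (R)-epichlorohydrin and is carried unchanged through the cyclopropane carbon. The second is set trans to it by thermodynamic equilibration at the lactone α-carbon after decarboxylation.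

Key step: step 2

Assumption: aryl Grignard 6 (as a THF solution) and benzylic bromide 7 are bought, and 7 is used fresh because it is a labile electron-rich benzylic halide.

**Step 1**
Reactants: 1 dimethyl malonate; 2 (R)-epichlorohydrin
Product: 5 methyl (1S,5R)-2-oxo-3-oxabicyclo[3.1.0]hexane-1-carboxylate, via epoxy malonate 3 (not isolated), via hydroxymethylcyclopropane diester 4 (not isolated)
Conditions: NaOMe (1.05 equiv), MeOH, 0 °C → reflux
Reagents that add atoms: none
Why: Tandem malonate alkylation–cyclopropanation–lactonisation, known for malonic esters and epichlorohydrin: the malonate anion opens the epoxide at its CH2 terminus, the alkoxide closes on CH2Cl to the transposed epoxide 3, a 3-exo-tet attack of the re-formed malonate anion inverts the stereocentre to give cyclopropane 4, and its alkoxide lactonises onto the cis ester, so that both stereocentres of 5 derive from the single centre of 2.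

**Step 2**
Reactants: 5 methyl (1S,5R)-2-oxo-3-oxabicyclo[3.1.0]hexane-1-carboxylate; 6 3,4-dimethoxyphenylmagnesium bromide; 7 3,4-dimethoxybenzyl bromide
Product: 9 methyl (3R,4R)-3,4-bis(3,4-dimethoxybenzyl)-2-oxotetrahydrofuran-3-carboxylate, via bromomagnesium enolate 8 (not isolated)
Conditions: 6 (1.15 equiv), CuI (15 mol %), THF, −40 → −20 °C; then 7 (1.5 equiv), DMPU, −20 °C → rt
Reagents that add atoms: none
Why: The arylcopper species formed from 6 and catalytic CuI attacks the cyclopropane CH2 (C6) of 5 in an SN2-like homoconjugate addition; the C1–C6 bond breaks because C1 leaves as a carbanion stabilised by both the lactone C=O and the CO2Me group, and relief of three-ring strain drives formation of the aryl–CH2 bond and delivers chelated enolate 8, which is C-benzylated by 7 once DMPU loosens the magnesium chelate. The closest known reaction type is the copper-catalysed Grignard opening of this same bicyclic cyclopropane lactone class to 4-substituted 2-oxotetrahydrofuran-3-carboxylates, followed here in the same flask by a malonate-type enolate alkylation. No ring is closed: the three-membered ring is opened and the five-membered lactone is kept. C5 of 5 keeps all its bonds and becomes C4 of 9 with its (R) arrangement unchanged, while the new quaternary C3 is set by approach of 7 anti to the C4 benzyl group (its configuration is of no consequence, since C3 is reset in step 3). The step needs attack at C6 and not at C5 or at a carbonyl carbon, which the unhindered primary carbon, the soft copper nucleophile and the low temperature should secure, and the small excess of 6 limits coupling of leftover aryl metal with 7.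

**Step 3**
Reactants: 9 methyl (3R,4R)-3,4-bis(3,4-dimethoxybenzyl)-2-oxotetrahydrofuran-3-carboxylate
Product: 12 (3R,4R)-3,4-bis(3,4-dimethoxybenzyl)dihydrofuran-2(3H)-one, via lithium carboxylate 10 (not isolated), via lithium enolate 11 (not isolated)
Conditions: LiCl (3 equiv), H2O (2 equiv), DMSO, 150 °C; then DBU (cat.), PhMe, 60 °C
Reagents that add atoms: none
Why: Krapcho dealkoxycarbonylation: chloride demethylates the ester by SN2 at CH3 to carboxylate 10, loss of CO2 gives enolate 11, and protonation followed by DBU equilibration of the enolisable C3–H places the C3 benzyl trans to the untouched C4 benzyl under thermodynamic control.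

**Step 4**
Reactants: 12 (3R,4R)-3,4-bis(3,4-dimethoxybenzyl)dihydrofuran-2(3H)-one
Product: 13 (2R,3R)-2,3-bis(3,4-dimethoxybenzyl)butane-1,4-diol
Conditions: LiAlH4, THF, 0 °C → rt; aqueous NaOH work-up
Reagents that add atoms: none
Why: Lithium aluminium hydride reduction of a γ-lactone to the 1,4-diol, which leaves the aryl methyl ethers alone and breaks no bond at either stereocentre.

**Step 5**
Reactants: 13 (2R,3R)-2,3-bis(3,4-dimethoxybenzyl)butane-1,4-diol
Product: 15 (3R,4R)-3,4-bis(3,4-dimethoxybenzyl)tetrahydrofuran, via monotosylate 14 (not isolated)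
Conditions: TsCl (1.1 equiv), pyridine, 0 → 50 °C
Reagents that add atoms: none
Why: Cyclodehydration by mono-sulfonylation and intramolecular Williamson etherification: one of the two homotopic primary alcohols is tosylated and the other displaces the tosylate in a 5-exo-tet closure, with no bond to a stereocentre made or broken.

**Compound list**

1 | dimethyl malonate | COC(=O)CC(=O)OC | starting material
2 | (R)-epichlorohydrin, (2R)-2-(chloromethyl)oxirane | ClC[C@H]1CO1 | starting material
3 | dimethyl 2-{[(2R)-oxiran-2-yl]methyl}propanedioate | COC(=O)C(C(=O)OC)C[C@@H]1CO1 | intermediate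
4 | dimethyl (2R)-2-(hydroxymethyl)cyclopropane-1,1-dicarboxylate (present as its alkoxide in the basic medium) | COC(=O)C1(C(=O)OC)C[C@H]1CO | intermediate
5 | methyl (1S,5R)-2-oxo-3-oxabicyclo[3.1.0]hexane-1-carboxylate | COC(=O)[C@]12C[C@H]1COC2=O | intermediate
6 | 3,4-dimethoxyphenylmagnesium bromide | COc1ccc([Mg]Br)cc1OC | starting material
7 | 3,4-dimethoxybenzyl bromide | COc1ccc(CBr)cc1OC | starting material
8 | bromomagnesium enolate of methyl (4R)-4-(3,4-dimethoxybenzyl)-2-oxotetrahydrofuran-3-carboxylate | COC(=O)C1=C(O[Mg]Br)OC[C@@H]1Cc1ccc(OC)c(OC)c1 | intermediate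
9 | methyl (3R,4R)-3,4-bis(3,4-dimethoxybenzyl)-2-oxotetrahydrofuran-3-carboxylate | COC(=O)[C@]1(Cc2ccc(OC)c(OC)c2)C(=O)OC[C@@H]1Cc1ccc(OC)c(OC)c1 | intermediate
10 | lithium (3R,4R)-3,4-bis(3,4-dimethoxybenzyl)-2-oxotetrahydrofuran-3-carboxylate | [Li+].[O-]C(=O)[C@]1(Cc2ccc(OC)c(OC)c2)C(=O)OC[C@@H]1Cc1ccc(OC)c(OC)c1 | intermediate
11 | lithium enolate of (4R)-3,4-bis(3,4-dimethoxybenzyl)dihydrofuran-2(3H)-one | [Li]OC1=C(Cc2ccc(OC)c(OC)c2)[C@@H](Cc2ccc(OC)c(OC)c2)CO1 | intermediate
12 | (3R,4R)-3,4-bis(3,4-dimethoxybenzyl)dihydrofuran-2(3H)-one | COc1ccc(C[C@H]2C(=O)OC[C@@H]2Cc2ccc(OC)c(OC)c2)cc1OC | intermediate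
13 | (2R,3R)-2,3-bis(3,4-dimethoxybenzyl)butane-1,4-diol | COc1ccc(C[C@@H](CO)[C@H](CO)Cc2ccc(OC)c(OC)c2)cc1OC | intermediate
14 | (2R,3R)-2,3-bis(3,4-dimethoxybenzyl)-4-hydroxybutyl 4-methylbenzenesulfonate | COc1ccc(C[C@@H](COS(=O)(=O)c3ccc(C)cc3)[C@H](CO)Cc2ccc(OC)c(OC)c2)cc1OC | intermediate
15 | (3R,4R)-3,4-bis(3,4-dimethoxybenzyl)tetrahydrofuran (trans) | COc1ccc(C[C@H]2COC[C@@H]2Cc2ccc(OC)c(OC)c2)cc1OC | target

Total step count: 5
Longest linear sequence: 5 steps (1 and 2 to 15)

**Steps most likely to fail**

Step 2. The chelated bromomagnesium enolate 8 may be alkylated too slowly, so that it survives to the work-up and is only protonated, or bromide 7 may be used up by leftover aryl metal. The fallback sets out from 5 and 6 and comes back at 12. The copper-catalysed opening is run alone and quenched with dilute HCl to give methyl (4R)-4-(3,4-dimethoxybenzyl)-2-oxotetrahydrofuran-3-carboxylate F1. Krapcho dealkoxycarbonylation (LiCl, wet DMSO, 140 °C) should then give (R)-4-(3,4-dimethoxybenzyl)dihydrofuran-2(3H)-one F2. Deprotonation with LiHMDS in THF at −78 °C gives the lithium lactone enolate F3, and its alkylation with 7 (DMPU) anti to the C4 substituent should give the trans lactone 12 directly under kinetic control. Compound 9 and step 3 are bypassed.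

Step 3. At 150 °C chloride may also attack the lactone O–CH2 carbon or an aryl methyl ether, and protonation of enolate 11 from the face away from the C4 substituent places the benzyl groups cis, so that an incomplete equilibration would leave the wrong relative configuration. The fallback sets out from 9 and comes back at 12. Saponification with KOH in aqueous methanol at reflux opens the lactone and hydrolyses the ester to dipotassium 2-(3,4-dimethoxybenzyl)-2-[(2R)-1-(3,4-dimethoxyphenyl)-3-hydroxypropan-2-yl]propanedioate F4. Acidification with HCl relactonises it to (4R)-3,4-bis(3,4-dimethoxybenzyl)-2-oxotetrahydrofuran-3-carboxylic acid F5 (both C3 epimers). Heating in toluene at reflux should decarboxylate this malonic-type acid without any halide, and DBU in the same solution should equilibrate C3 to give 12.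

Step 1. Direct displacement of chloride competes with epoxide opening and leads to the enantiomeric bicycle, so enantiopurity may be eroded, and the epoxide may oligomerise. The fallback sets out from 1 and comes back at 5. (R)-Glycidol F6 (purchased) is converted with Tf2O and 2,6-lutidine in CH2Cl2 at −30 °C into (S)-glycidyl triflate F7; the descriptor changes by priority only. The sodium enolate of 1 (NaH, THF, 0 °C) should displace the triflate faster than it opens the epoxide and so give the same epoxide 3 by a single pathway. On warming, 3 closes to 4 and lactonises to 5.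

**Further compounds**

F1 | step 2 | methyl (4R)-4-(3,4-dimethoxybenzyl)-2-oxotetrahydrofuran-3-carboxylate (C3 epimers) | COC(=O)C1C(=O)OC[C@@H]1Cc1ccc(OC)c(OC)c1
F2 | step 2 | (R)-4-(3,4-dimethoxybenzyl)dihydrofuran-2(3H)-one | O=C1OC[C@H](Cc2ccc(OC)c(OC)c2)C1
F3 | step 2 | lithium enolate of (R)-4-(3,4-dimethoxybenzyl)dihydrofuran-2(3H)-one | [Li]OC1=C[C@@H](Cc2ccc(OC)c(OC)c2)CO1
F4 | step 3 | dipotassium 2-(3,4-dimethoxybenzyl)-2-[(2R)-1-(3,4-dimethoxyphenyl)-3-hydroxypropan-2-yl]propanedioate | [K+].[K+].[O-]C(=O)C(Cc1ccc(OC)c(OC)c1)(C([O-])=O)[C@H](CO)Cc1ccc(OC)c(OC)c1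
F5 | step 3 | (4R)-3,4-bis(3,4-dimethoxybenzyl)-2-oxotetrahydrofuran-3-carboxylic acid (C3 epimers) | OC(=O)C1(Cc2ccc(OC)c(OC)c2)C(=O)OC[C@@H]1Cc1ccc(OC)c(OC)c1
F6 | step 1 | (R)-glycidol (purchased) | OC[C@@H]1CO1
F7 | step 1 | (S)-glycidyl triflate, (2S)-oxiran-2-ylmethyl trifluoromethanesulfonate | FC(F)(F)S(=O)(=O)OC[C@@H]1CO1
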